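(All runs were computed for substances that don't exist, and the scatter is random.)

Time favours spring, with 80 min against 20 min, yet the runs so far point to a different quantity.

| flask | D | J | E | remark | time |
|---|---|---|---|---|---|
| north | 0.098 M | 0.53 µM | 0.69 µM | run made earlier |  |
| south | 0.098 M | 1.3 µM | 0.69 µM | run made earlier |  |
| north-east | 0.11 M | 0.85 µM | 0.69 µM | run made earlier |  |
| spring | 0.098 M | 0.85 µM | 0.69 µM |  | 80 min |
| summer | 0.060 M | 0.40 µM | 0.69 µM |  | 20 min |

| run | time / min | Q / % | D / % |
|---|---|---|---|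
| north | 8.00 | 0.3 | 92.6 |
| north | 15.0 | 0 | 88.1 |
| north | 25.0 | 1.4 | 82.1 |
| north | 30.0 | 0.9 | 77.6 |
| north | 40.0 | 1.3 | 71.1 |
| north | 50.0 | 1.3 | 64.9 |
| north | 60.0 | 2.7 | 60.0 |
| south | 3.00 | 1.9 | 95.5 |
| south | 8.00 | 6.9 | 87.2 |
| south | 15.0 | 11.5 | 78.0 |
| south | 25.0 | 17.1 | 64.3 |
| south | 30.0 | 20.7 | 61.4 |
| south | 40.0 | 25.1 | 51.2 |
| south | 60.0 | 37.6 | 32.4 |
| north-east | 5.00 | 0.7 | 94.9 |
| north-east | 15.0 | 4.9 | 86.2 |
| north-east | 25.0 | 6.0 | 76.8 |
| north-east | 40.0 | 6.5 | 65.8 |
| north-east | 60.0 | 11.1 | 52.1 |

(each reading ± 1 percentage point)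

- the flask that ends with the higher amount of Q, in percent of the D charged, or "neither" when 2 percentage points or less lies between them (spring / summer / neither)
- final Q, as a percentage of the D charged, in spring
- final Q, as a percentage of the D charged, in summer

- the numbers in the tables scatter with a standard deviation of 1 percentage point
- reactions considered so far: D + J -> Q + J; J + E -> J.E; D -> X

Spring charges 0.85 µM of J against 0.69 µM of E. Taking E to bind J one to one, that leaves 0.160 µM as the excess of J, charged [J] less charged [E]: the J still free once E has been used up. At 60.0 min the north run, with an excess of −0.160 µM, read 2.7% of Q. North-east, at 0.160 µM, read 11.1%, and south, at 0.610 µM, read 37.6%.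

Turned round: on this reckoning, to end above spring, summer needs J left over after E, and more of it than spring has, its time being the shorter. Its charges give the opposite. Summer's J falls 0.290 µM short of its E, which makes J the limiting reagent of the binding, so summer is reckoned at north's low level of Q.

Spring has north-east's excess, so north-east's readings carry over, passing over spring's 0.098 M of D against 0.11 M:

share of lost D read as Q = 23.2%

D lost by 80 min = 58.1%

Q in spring = 13.5%

The forecast names spring, with 14.5% (12.5% to 17%) in spring, 1 percentage point above this reckoning, and 0.5% (0.1% to 1.2%) in summer: “Summer has J below E, so free J is tiny”.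

The flask with more Q is spring: 14.3% of Q in spring, 0.820% in summer.

    D + J → Q + J, rate k1*[D]*[J]/(1 + ([D]/Km1) + ([Q]/Kp1)) (4.12 mM, 23.8 mM, k = 2.69 × 10⁵ M⁻¹ min⁻¹)
    J + E → J.E (k = 30400 M⁻¹ s⁻¹)
    D → X (k = 0.00833 min⁻¹)

At 80.0 min spring holds 18.8% of its J free with E at 0%, and the excess over the charge gives 18.8%. A neighbour of summer, charged with 0.280 µM of E, has an excess of 0.120 µM, or 30.0% of its J; at 20.0 min it holds 30.3% free and ends with 5.22% of Q. Spring has not come to rest: at 800 min its Q reaches 32.9% with D at 0%. Summer keeps 0.820% of Q at 200 min, while its D sinks from 84.0% at 20.0 min to 18.7% at 200 min.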